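**Assumption:** the target has no stereocentre, so "single enantiomer" is met trivially; the one stereocentre that appears on the way (in 10, 11, 12) is carried as a racemate and is erased in step 7.

**Retrosynthetic overview**
1. Target ⇐ fluoride desilylation of the tris-silyl flavone.
2. Ring C (the pyranone) is the only ring made: its C4–C3 bond comes from the A-ring aldehyde carbon, converted by a carbene catalyst into an acyl anion that attacks the tethered alkyne; a base-mediated double-bond shift then creates the C2=C3 bond and the 3-prenyl group.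
3. The tether (O1–C2 bond) comes from Mitsunobu etherification of the symmetric A-ring phenol with a B-ring enynol.
4. Enynol ⇐ silylated 2,4,5-trihydroxybenzaldehyde + a lithium enynide (Corey–Fuchs from prenal); A-ring aldehyde ⇐ 2,4,6-trihydroxybenzaldehyde by double C-prenylation and 4-O-methylation.
5. Rings A and B are bought; ring C closes in the penultimate step.

**Route**

Step 1
Reactants: 1 2,4,6-trihydroxybenzaldehyde; 2 prenyl bromide (1-bromo-3-methylbut-2-ene, 2.2 equiv)
Product: 3 2,4,6-trihydroxy-3,5-bis(3-methylbut-2-en-1-yl)benzaldehyde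
Conditions: 10% aq. KOH, 0 °C to rt
Reagents that add atoms: none
Why: Phloroglucinol-type phenoxides alkylate at carbon in water (C-prenylation of acylphloroglucinols), and C-3 and C-5 are the only free ring carbons, so the regiochemistry is fixed and only the yield suffers from O- and gem-dialkylation.

Step 2
Reactants: 3 2,4,6-trihydroxy-3,5-bis(3-methylbut-2-en-1-yl)benzaldehyde
Product: 4 2,6-dihydroxy-4-methoxy-3,5-bis(3-methylbut-2-en-1-yl)benzaldehyde
Conditions: MeI (1.05 equiv), K2CO3 (1.0 equiv), acetone, rt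
Reagents that add atoms: iodomethane, CI
Why: Williamson ether synthesis; the 4-OH is para to the formyl group, the most acidic and the only hydroxyl not locked in a hydrogen bond to C=O, so it is methylated selectively.

Step 3
Reactants: 5 2,4,5-trihydroxybenzaldehyde
Product: 6 2,4,5-tris(tert-butyldimethylsilyloxy)benzaldehyde
Conditions: TBSCl (3.6 equiv), imidazole, DMF, rt
Reagents that add atoms: tert-butyldimethylsilyl chloride, CC(C)(C)[Si](C)(C)Cl
Why: Standard imidazole-promoted silylation masks the three B-ring phenols for the organolithium, Mitsunobu and carbene steps and is later removed by fluoride without acid, which would cyclise prenyl groups onto neighbouring hydroxyls.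

Step 4
Reactants: 7 3-methylbut-2-enal (prenal)
Product: 8 1,1-dibromo-4-methylpenta-1,3-diene
Conditions: CBr4, PPh3, CH2Cl2, 0 °C
Reagents that add atoms: carbon tetrabromide, BrC(Br)(Br)Br
Why: Corey–Fuchs dibromo-olefination (Wittig reaction of Ph3P=CBr2 with the enal).

Step 5
Reactants: 8 1,1-dibromo-4-methylpenta-1,3-diene; 6 2,4,5-tris(tert-butyldimethylsilyloxy)benzaldehyde
Product: 10 rac-5-methyl-1-[2,4,5-tris(tert-butyldimethylsilyloxy)phenyl]hex-4-en-2-yn-1-ol, via lithium 4-methylpent-3-en-1-yn-1-ide 9 (not isolated)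
Conditions: 8, n-BuLi (2 equiv per 8), THF, −78 °C; then 6, −78 °C; AcOH quench at −78 °C
Reagents that add atoms: none
Why: Second stage of the Corey–Fuchs sequence (Br/Li exchange, 1,2-shift, deprotonation) gives the lithium enynide, which adds 1,2 to the aldehyde; the carbinol centre is left racemic because it becomes sp2 C-2 of the flavone, and the cold acidic quench prevents O-to-O silyl migration from the ortho silyl ether.

Step 6
Reactants: 4 2,6-dihydroxy-4-methoxy-3,5-bis(3-methylbut-2-en-1-yl)benzaldehyde; 10 rac-5-methyl-1-[2,4,5-tris(tert-butyldimethylsilyloxy)phenyl]hex-4-en-2-yn-1-ol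
Product: 11 rac-2-hydroxy-4-methoxy-3,5-bis(3-methylbut-2-en-1-yl)-6-({5-methyl-1-[2,4,5-tris(tert-butyldimethylsilyloxy)phenyl]hex-4-en-2-yn-1-yl}oxy)benzaldehyde
Conditions: PPh3 (1.3 equiv), DIAD (1.3 equiv), THF (1 M), 0 °C to rt, sonication
Reagents that add atoms: none
Why: Mitsunobu etherification; the chelated phenol is acidic enough (pKa about 8) to protonate the betaine, the two hydroxyls of 4 are equivalent, the second one stays hydrogen-bonded and hindered so mono-etherification stops cleanly, and the configuration at the carbinol carbon is irrelevant.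

Step 7
Reactants: 11 rac-2-hydroxy-4-methoxy-3,5-bis(3-methylbut-2-en-1-yl)-6-({5-methyl-1-[2,4,5-tris(tert-butyldimethylsilyloxy)phenyl]hex-4-en-2-yn-1-yl}oxy)benzaldehyde
Product: 13 5-hydroxy-7-methoxy-3,6,8-tris(3-methylbut-2-en-1-yl)-2-[2,4,5-tris(tert-butyldimethylsilyloxy)phenyl]-4H-chromen-4-one, via (E)-exocyclic dienone 12 (not isolated)
Conditions: N-mesityl thiazolium precatalyst (3-mesityl-cyclohepta[d]thiazolium perchlorate, 10 mol %), K2CO3 (20 mol %), THF, 60 °C; then DBU (3 equiv), 60 °C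
Reagents that add atoms: none
Why: Proposed new method: the carbene adds to the formyl group to give a catalyst-bound Breslow enaminol (acyl anion equivalent) whose carbon attacks the proximal alkyne carbon 6-exo-dig with concerted O–H transfer to the distal carbon (Conia-ene-like syn addition, hence E), and DBU then removes the benzylic, allylic, α-oxy C2–H of 12 to give a pentadienyl anion that is protonated kinetically at its central carbon, which aromatises the pyranone, unveils the 3-prenyl group and erases the C-2 stereocentre in an atom-economic isomerisation with no co-product; the closest known reaction is the NHC-catalysed intramolecular hydroacylation of unactivated alkynes in 2-(propargyloxy)benzaldehydes to (E)-3-alkylidenechroman-4-ones and their exo-to-endo isomerisation to 3-alkylchromones.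

Step 8
Reactants: 13 5-hydroxy-7-methoxy-3,6,8-tris(3-methylbut-2-en-1-yl)-2-[2,4,5-tris(tert-butyldimethylsilyloxy)phenyl]-4H-chromen-4-one
Product: 14 5-hydroxy-7-methoxy-3,6,8-tris(3-methylbut-2-en-1-yl)-2-(2,4,5-trihydroxyphenyl)-4H-chromen-4-one (CNP0330304.0)
Conditions: TBAF (3.5 equiv), AcOH (3.5 equiv), degassed THF, 0 °C, Ar
Reagents that add atoms: none
Why: Fluoride cleavage of aryl silyl ethers driven by the Si–F bond; acetic acid buffering keeps the air-sensitive hydroxyquinol ring protonated, and the prenyl groups, the methyl ether and the chelated 5-OH are untouched.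

**Compound list**
1 | 2,4,6-trihydroxybenzaldehyde | O=Cc1c(O)cc(O)cc1O | starting material
2 | prenyl bromide (1-bromo-3-methylbut-2-ene) | CC(C)=CCBr | starting material
3 | 2,4,6-trihydroxy-3,5-bis(3-methylbut-2-en-1-yl)benzaldehyde | O=Cc1c(O)c(CC=C(C)C)c(O)c(CC=C(C)C)c1O | intermediate
4 | 2,6-dihydroxy-4-methoxy-3,5-bis(3-methylbut-2-en-1-yl)benzaldehyde | O=Cc1c(O)c(CC=C(C)C)c(OC)c(CC=C(C)C)c1O | intermediate
5 | 2,4,5-trihydroxybenzaldehyde | O=Cc1cc(O)c(O)cc1O | starting material
6 | 2,4,5-tris(tert-butyldimethylsilyloxy)benzaldehyde | O=Cc1cc(O[Si](C)(C)C(C)(C)C)c(O[Si](C)(C)C(C)(C)C)cc1O[Si](C)(C)C(C)(C)C | intermediate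
7 | 3-methylbut-2-enal (prenal) | CC(C)=CC=O | starting material
8 | 1,1-dibromo-4-methylpenta-1,3-diene | CC(C)=CC=C(Br)Br | intermediate
9 | lithium 4-methylpent-3-en-1-yn-1-ide (not isolated) | [Li]C#CC=C(C)C | intermediate
10 | rac-5-methyl-1-[2,4,5-tris(tert-butyldimethylsilyloxy)phenyl]hex-4-en-2-yn-1-ol | CC(C)=CC#CC(O)c1cc(O[Si](C)(C)C(C)(C)C)c(O[Si](C)(C)C(C)(C)C)cc1O[Si](C)(C)C(C)(C)C | intermediate
11 | rac-2-hydroxy-4-methoxy-3,5-bis(3-methylbut-2-en-1-yl)-6-({5-methyl-1-[2,4,5-tris(tert-butyldimethylsilyloxy)phenyl]hex-4-en-2-yn-1-yl}oxy)benzaldehyde | O=Cc1c(O)c(CC=C(C)C)c(OC)c(CC=C(C)C)c1OC(C#CC=C(C)C)c1cc(O[Si](C)(C)C(C)(C)C)c(O[Si](C)(C)C(C)(C)C)cc1O[Si](C)(C)C(C)(C)C | intermediate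
12 | rac-(E)-5-hydroxy-7-methoxy-3-(3-methylbut-2-en-1-ylidene)-6,8-bis(3-methylbut-2-en-1-yl)-2-[2,4,5-tris(tert-butyldimethylsilyloxy)phenyl]chroman-4-one (not isolated) | COc1c(CC=C(C)C)c(O)c2C(=O)/C(=C/C=C(C)C)C(c3cc(O[Si](C)(C)C(C)(C)C)c(O[Si](C)(C)C(C)(C)C)cc3O[Si](C)(C)C(C)(C)C)Oc2c1CC=C(C)C | intermediate
13 | 5-hydroxy-7-methoxy-3,6,8-tris(3-methylbut-2-en-1-yl)-2-[2,4,5-tris(tert-butyldimethylsilyloxy)phenyl]-4H-chromen-4-one | COc1c(CC=C(C)C)c(O)c2c(=O)c(CC=C(C)C)c(-c3cc(O[Si](C)(C)C(C)(C)C)c(O[Si](C)(C)C(C)(C)C)cc3O[Si](C)(C)C(C)(C)C)oc2c1CC=C(C)C | intermediate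
14 | 5-hydroxy-7-methoxy-3,6,8-tris(3-methylbut-2-en-1-yl)-2-(2,4,5-trihydroxyphenyl)-4H-chromen-4-one | COc1c(CC=C(C)C)c(O)c2c(=O)c(CC=C(C)C)c(-c3cc(O)c(O)cc3O)oc2c1CC=C(C)C | target

**Step count**
Total: 8 steps. Longest linear sequence: 5 steps (5 → 6 → 10 → 11 → 13 → 14, or equally 1 → 3 → 4 → 11 → 13 → 14).

**Steps most likely to fail, with fallbacks**

Step 7 (most at risk). The aldehyde is flanked by two oxygens and chelated to a free phenol, the acceptor is a conjugated enyne behind an ionisable benzylic ether, and the final protonation must occur at the central carbon and not at the chain terminus. The fallback keeps the carbene-generated acyl anion but gives it an activated alkynoate, for which the double-bond shift is driven by ester acidity, and builds the prenyl group afterwards. It sets out from 6 and 4 and comes back at 13. Lithiated methyl propiolate (methyl propiolate, LiHMDS, THF, −78 °C) is added to 6 to give methyl 4-hydroxy-4-[2,4,5-tris(tert-butyldimethylsilyloxy)phenyl]but-2-ynoate F1. Mitsunobu coupling with 4 gives the aryl ether methyl 4-[2-formyl-3-hydroxy-5-methoxy-4,6-bis(3-methylbut-2-en-1-yl)phenoxy]-4-[2,4,5-tris(tert-butyldimethylsilyloxy)phenyl]but-2-ynoate F2. An intramolecular Stetter reaction (thiazolium or triazolium precatalyst, i-Pr2NEt, toluene) gives the exocyclic alkylidene ester F3, which is not isolated because its C2–H is now γ to the ester and tautomerises under the amine base to the flavone-3-acetic ester F4. DIBAL-H (2.2 equiv, CH2Cl2, −78 °C) reduces F4 to the flavone-3-acetaldehyde F5. Wittig reaction with isopropylidenetriphenylphosphorane (2.2 equiv, THF, −78 to 0 °C) then gives 13.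

Step 6. The Mitsunobu reaction joins a hindered, chelated phenol to a secondary carbinol that ionises very easily; N-alkylation of the hydrazide and allenyl ether formation are possible. The fallback avoids the secondary ether and brings the B ring in last through a C-2 metallated chromone. It sets out from 4 and comes back at 13. Sonogashira coupling of propargyl alcohol with 1-bromo-2-methylprop-1-ene (Pd(PPh3)2Cl2, CuI, Et3N) gives 5-methylhex-4-en-2-yn-1-ol F6. Mitsunobu coupling of this primary alcohol with 4 gives 2-hydroxy-4-methoxy-3,5-bis(3-methylbut-2-en-1-yl)-6-[(5-methylhex-4-en-2-yn-1-yl)oxy]benzaldehyde F7. The same carbene catalysis, now on the directly precedented substrate type, gives the exocyclic dienone (E)-5-hydroxy-7-methoxy-3-(3-methylbut-2-en-1-ylidene)-6,8-bis(3-methylbut-2-en-1-yl)chroman-4-one F8, which is not isolated and is isomerised with DBU or t-BuOK to 5-hydroxy-7-methoxy-3,6,8-tris(3-methylbut-2-en-1-yl)-4H-chromen-4-one F9. Separately, benzene-1,2,4-triol is silylated (TBSCl, imidazole) to 1,2,4-tris(tert-butyldimethylsilyloxy)benzene F10 and iodinated (NIS, MeCN) at the position para to one oxygen and ortho to another, giving 1-iodo-2,4,5-tris(tert-butyldimethylsilyloxy)benzene F11. Chromone F9 is zincated at C-2 with TMPZnCl·LiCl (2.5 equiv, THF; the first equivalent is taken by the 5-OH) to the C-2 zincated chromone F12, and Negishi coupling with F11 (Pd(dba)2, SPhos, 50 °C) gives 13.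

Step 1. The trianion of 1 also gives mono-, O- and gem-diprenylated products, so the yield is low. The fallback reverses the order so that the ring being prenylated is a resorcinol and no longer a phloroglucinol. It sets out from 1 and comes back at 4, skipping 3. Selective 4-O-methylation (MeI 1.0 equiv, Li2CO3, DMF, 40 °C) gives 2,6-dihydroxy-4-methoxybenzaldehyde F13. Its disodium salt is then C-prenylated at the two remaining ring positions in a non-polar medium (NaH, toluene, prenyl bromide 2, 0 °C to rt; ortho-C-alkylation of a tight phenoxide ion pair) to give 4.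

**Further compounds**
F1 | step 7 | methyl 4-hydroxy-4-[2,4,5-tris(tert-butyldimethylsilyloxy)phenyl]but-2-ynoate (racemic) | COC(=O)C#CC(O)c1cc(O[Si](C)(C)C(C)(C)C)c(O[Si](C)(C)C(C)(C)C)cc1O[Si](C)(C)C(C)(C)C
F2 | step 7 | methyl 4-[2-formyl-3-hydroxy-5-methoxy-4,6-bis(3-methylbut-2-en-1-yl)phenoxy]-4-[2,4,5-tris(tert-butyldimethylsilyloxy)phenyl]but-2-ynoate (racemic) | COC(=O)C#CC(Oc1c(C=O)c(O)c(CC=C(C)C)c(OC)c1CC=C(C)C)c1cc(O[Si](C)(C)C(C)(C)C)c(O[Si](C)(C)C(C)(C)C)cc1O[Si](C)(C)C(C)(C)C
F3 | step 7 | methyl 2-{5-hydroxy-7-methoxy-6,8-bis(3-methylbut-2-en-1-yl)-4-oxo-2-[2,4,5-tris(tert-butyldimethylsilyloxy)phenyl]chroman-3-ylidene}acetate (racemic, not isolated) | COC(=O)C=C1C(=O)c2c(O)c(CC=C(C)C)c(OC)c(CC=C(C)C)c2OC1c1cc(O[Si](C)(C)C(C)(C)C)c(O[Si](C)(C)C(C)(C)C)cc1O[Si](C)(C)C(C)(C)C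
F4 | step 7 | methyl 2-{5-hydroxy-7-methoxy-6,8-bis(3-methylbut-2-en-1-yl)-4-oxo-2-[2,4,5-tris(tert-butyldimethylsilyloxy)phenyl]-4H-chromen-3-yl}acetate | COC(=O)Cc1c(-c2cc(O[Si](C)(C)C(C)(C)C)c(O[Si](C)(C)C(C)(C)C)cc2O[Si](C)(C)C(C)(C)C)oc2c(CC=C(C)C)c(OC)c(CC=C(C)C)c(O)c2c1=O
F5 | step 7 | 2-{5-hydroxy-7-methoxy-6,8-bis(3-methylbut-2-en-1-yl)-4-oxo-2-[2,4,5-tris(tert-butyldimethylsilyloxy)phenyl]-4H-chromen-3-yl}acetaldehyde | O=CCc1c(-c2cc(O[Si](C)(C)C(C)(C)C)c(O[Si](C)(C)C(C)(C)C)cc2O[Si](C)(C)C(C)(C)C)oc2c(CC=C(C)C)c(OC)c(CC=C(C)C)c(O)c2c1=O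
F6 | step 6 | 5-methylhex-4-en-2-yn-1-ol | CC(C)=CC#CCO
F7 | step 6 | 2-hydroxy-4-methoxy-3,5-bis(3-methylbut-2-en-1-yl)-6-[(5-methylhex-4-en-2-yn-1-yl)oxy]benzaldehyde | O=Cc1c(O)c(CC=C(C)C)c(OC)c(CC=C(C)C)c1OCC#CC=C(C)C
F8 | step 6 | (E)-5-hydroxy-7-methoxy-3-(3-methylbut-2-en-1-ylidene)-6,8-bis(3-methylbut-2-en-1-yl)chroman-4-one (not isolated) | COc1c(CC=C(C)C)c(O)c2C(=O)/C(=C/C=C(C)C)COc2c1CC=C(C)C
F9 | step 6 | 5-hydroxy-7-methoxy-3,6,8-tris(3-methylbut-2-en-1-yl)-4H-chromen-4-one | COc1c(CC=C(C)C)c(O)c2c(=O)c(CC=C(C)C)coc2c1CC=C(C)C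
F10 | step 6 | 1,2,4-tris(tert-butyldimethylsilyloxy)benzene | CC(C)(C)[Si](C)(C)Oc1ccc(O[Si](C)(C)C(C)(C)C)c(O[Si](C)(C)C(C)(C)C)c1
F11 | step 6 | 1-iodo-2,4,5-tris(tert-butyldimethylsilyloxy)benzene | Ic1cc(O[Si](C)(C)C(C)(C)C)c(O[Si](C)(C)C(C)(C)C)cc1O[Si](C)(C)C(C)(C)C
F12 | step 6 | C-2 chlorozincated chromone, chlorozinc 5-phenoxide (not isolated) | COc1c(CC=C(C)C)c(O[Zn]Cl)c2c(=O)c(CC=C(C)C)c([Zn]Cl)oc2c1CC=C(C)C
F13 | step 1 | 2,6-dihydroxy-4-methoxybenzaldehyde | O=Cc1c(O)cc(OC)cc1O
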